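A closed, stirred, isothermal vessel brings starting material in the first phase together with reagent held in a second phase. Target is counted with its product in the second phase.

- violet: starting material 10 mM; reagent in the second phase 0.90 equiv; run made earlier
- flask: starting material 20 mM; reagent in the second phase 0.900 equiv; time 12 min; volume of the second phase over the first 1.0

violet run (percent of the starting material charged)

| time / min | target / % | starting material / % |
|---|---|---|
| 0.200 | 1.9 | 98.7 |
| 0.667 | 3.4 | 93.6 |
| 1.00 | 4.6 | 88.8 |
| 1.50 | 5.2 | 83.8 |
| 2.50 | 7.8 | 70.8 |

(readings scatter by 1 percentage point)

- target and product in the second phase together at 12 min, in percent of the starting material charged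
- part of the starting material charged that has reacted at 12 min

- amounts and yields of target count product in the second phase too
- in the second phase: reagent in the second phase, product in the second phase; everything else is in the first
- charges count per volume of the first phase; a concentration in a rate is the amount of a species over the volume of its own phase; every rate counts per litre of the first phase
- the numbers in the tables scatter with a standard deviation of 1 percentage point
- the earlier runs hold the two phases in the same ratio of volumes as the flask asked about

Target in a running flask is an intermediate, so its amount depends on what enters and what leaves. In the violet run between 1.00 min and 2.50 min, starting material falls by F = 0.120 min⁻¹ of its charge, while target gains 0.0213 min⁻¹, which is slower. By the last reading of the violet run, 21.4 % of the charge is unseen.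

Take the lost starting material as the feed of target P, which leaves by a first-order step: dP/dt = F − P/τ. With the mean target of 6.20 % over that interval, the holding time of target, the mean stay of target between feed and loss, is τ = 0.628 min, a reading that carries the scatter. Target then levels off at L = Fτ = 7.54 %.

The flask has the same equivalents at twice the concentration, and one run cannot test the order. Carrying F over in percent of the charge, this reckoning puts the flask's target at about L at 12 min, or lower if the feed has fallen by then, L being Fτ. If reagent, the limiting reagent, is used one to one, its 0.900 equiv bounds conversion in the flask.

The forecast, at 19 % and 75 %, holds that “Target tracks conversion”, and its target stands above L. The flask gives 7.21 % and 79.9 %.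

    reagent in the reaction phase ⇌ reagent in the second phase, rate k1*([reagent in the reaction phase] - [reagent in the second phase]/K1) per volume of the first phase (partition coefficient = 1.40, kL = 0.00560 s⁻¹)
    starting material + reagent in the reaction phase → target (k = 3.70 M⁻¹ s⁻¹)
    target ⇌ product in the second phase, rate k3*([target] - [product in the second phase]/K3) per volume of the first phase (partition coefficient = 1.10, kL = 0.0250 s⁻¹)
    target → decomposed product (k = 0.00170 s⁻¹)
    target ⇌ isomer of the product (K = 12.0, k = 0.0430 s⁻¹)
    target → over-reaction product (k = 0.00900 s⁻¹)

The flask's target ends 0.33 percentage points below L, though it read 8.92 % at 6.00 min. Over the second half of the time the flask's starting material goes at 0.0301 min⁻¹, less than the feed of 0.115 min⁻¹ that τ asks for the final 7.21 %. At 12.0 min isomer of the product stands at 42.3 % in the flask, and the forward half-life of target to it, 0.27 min, is short against 12 min. The neighbouring flask, charged with 8.0 mM of starting material at the same equivalents, reaches 73.8 % conversion and gives 6.96 %, which is 0.58 points below L.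

The data are calculated for an exercise; noise was put on by code.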